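**Plan**
- Retrosynthesis cuts the C(sp3)–C(sp2) bond between C1' of the hexadecyl chain and ring carbon C3, giving hexadecanal, 2-hydroxy-5-methoxy-1,4-benzoquinone and a hydride donor. The C2 hydroxyl is traced back to a second methoxy group (symmetrical 2,5-dimethoxy-1,4-benzoquinone) and the aldehyde to hexadecan-1-ol.
- Enabling feature: in the six-membered quinone ring, HO–C2=C3–C4=O is a vinylogous carboxylic acid, so C3 is an enol carbon that condenses with an aldehyde. The resulting C3-alkylidene, flanked by the C2 and C4 carbonyls, is an ortho-quinone methide that accepts hydride. C6 lies in the MeO–C5=C6–C1=O vinylogous ester, cannot ionise and stays untouched.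
- Forward: the ring is bought intact and no ring is formed. Step 1 makes the aldehyde, step 2 unmasks one hydroxyl, and step 3 joins the C16 chain to C3 in a three-component reductive alkylation at the quinone oxidation level, without protecting groups, giving the target directly.
- Stereochemistry: the target has no stereocentre and no stereogenic double bond. The geometry of the transient alkylidene is irrelevant because that double bond is reduced.

Key step: step 3

Remark: the target is taken as the 2-hydroxy-1,4-quinone tautomer drawn in its SMILES. Hexadecanal is made fresh because long-chain aldehydes oxidise and trimerise on storage. Methanol is the co-solvent in step 3 so that any exchange at the C5 methoxy group is degenerate.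

Step 1
Reactants: 1 hexadecan-1-ol
Product: 2 hexadecanal
Conditions: TEMPO (10 mol%), PhI(OAc)2 (1.1 equiv), CH2Cl2, 25 °C
Reagents that add atoms: none
Why: TEMPO-catalysed oxoammonium oxidation of a primary alcohol with PhI(OAc)2 as terminal oxidant should stop at the aldehyde in anhydrous CH2Cl2, and the aldehyde is used at once.

Step 2
Reactants: 3 2,5-dimethoxy-1,4-benzoquinone
Product: 5 2-hydroxy-5-methoxy-1,4-benzoquinone, via sodium quinonate salt 4 (not isolated)
Conditions: NaOH (1 M aq, 1.2 equiv), THF/H2O, 0 to 25 °C; then HCl (1 M aq) to pH 1
Reagents that add atoms: sodium hydroxide, [Na+].[OH-]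
Why: Vinylogous ester saponification by addition–elimination of hydroxide at a methoxy-bearing carbon; the two methoxy groups of 3 are equivalent, and the delocalised vinylogous carboxylate 4 formed after the first hydrolysis should resist a second attack, so the reaction should stop at the mono-ether.

Step 3
Reactants: 2 hexadecanal; 5 2-hydroxy-5-methoxy-1,4-benzoquinone; 6 diethyl 2,6-dimethyl-1,4-dihydropyridine-3,5-dicarboxylate (Hantzsch ester)
Product: 8 3-hexadecyl-2-hydroxy-5-methoxy-1,4-benzoquinone, via alkylidene trione 7 (not isolated)
Conditions: 2 (1.2 equiv), 6 (1.2 equiv), L-proline (20 mol%), CH2Cl2/MeOH, 25 °C, N2; work-up in air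
Reagents that add atoms: none
Why: L-proline condenses with aldehyde 2 to an iminium ion, which is attacked by C3 of 5, the enol carbon of the HO–C2=C3–C4=O vinylogous acid, and loss of the amine gives alkylidene trione 7 (Knoevenagel condensation); the exocyclic carbon of this ortho-quinone methide then takes hydride from C4 of Hantzsch ester 6, and protonation of the enolate restores the hydroxyquinone, with aromatisation of 6 to the pyridine as driving force. The closest known reaction type is the amino-acid-catalysed three-component reductive alkylation (Knoevenagel condensation–transfer hydrogenation cascade) of cyclic 1,3-dicarbonyls and of hydroxyquinones such as 2-hydroxy-1,4-naphthoquinone and 2,5-dihydroxy-1,4-benzoquinone. No ring is closed and no stereocentre is formed. The step needs site selectivity for C3 over C6 and C- over O-alkylation: only C3 belongs to an ionisable vinylogous acid, C6 is held in the non-ionisable C5-methoxy vinylogous ester, and O-adducts of the aldehyde are reversible hemiacetals that cannot be reduced. Mono-alkylation is secured because the product has no further enol CH, and hydride delivery to 7 instead of the ring carbonyls is expected because the hydroxy- and methoxy-substituted quinone is a weak oxidant and any hydroquinone formed would reoxidise in air on work-up.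

**Compound list**
1 | hexadecan-1-ol | CCCCCCCCCCCCCCCCO | starting material
2 | hexadecanal | CCCCCCCCCCCCCCCC=O | intermediate
3 | 2,5-dimethoxy-1,4-benzoquinone | COC1=CC(=O)C(OC)=CC1=O | starting material
4 | sodium 4-methoxy-3,6-dioxocyclohexa-1,4-dien-1-olate (sodium quinonate salt) | COC1=CC(=O)C([O-])=CC1=O.[Na+] | intermediate
5 | 2-hydroxy-5-methoxy-1,4-benzoquinone | COC1=CC(=O)C(O)=CC1=O | intermediate
6 | diethyl 2,6-dimethyl-1,4-dihydropyridine-3,5-dicarboxylate (Hantzsch ester) | CCOC(=O)C1=C(C)NC(C)=C(C(=O)OCC)C1 | starting material
7 | 3-hexadecylidene-5-methoxycyclohex-5-ene-1,2,4-trione (alkylidene trione, alkene geometry undefined) | CCCCCCCCCCCCCCCC=C1C(=O)C(=O)C=C(OC)C1=O | intermediate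
8 | 3-hexadecyl-2-hydroxy-5-methoxy-1,4-benzoquinone | CCCCCCCCCCCCCCCCC1=C(O)C(=O)C=C(OC)C1=O | target

**Summary**
Total step count: 3. Longest linear sequence: 2 steps (step 1 then step 3, or step 2 then step 3).

**Risks and fallbacks**

The riskiest is step 3. The transient alkylidene may be captured by a second hydroxyquinone in a Michael addition that outruns hydride transfer, or the amine catalyst may be consumed by addition–elimination at the methoxy-bearing carbon. The fallback for step 3 changes the bond-forming manifold from ionic to radical and sets out from compound 3. A Minisci-type decarboxylative radical alkylation of an excess of 3 with heptadecanoic acid (AgNO3 cat., (NH4)2S2O8, MeCN/H2O, 70 °C) should give 3-hexadecyl-2,5-dimethoxy-1,4-benzoquinone F1. Selective acid hydrolysis (70% HClO4, dioxane, 25 °C) of the C2 methoxy group, which the neighbouring chain twists out of conjugation, then returns to the route at compound 8.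

Second in risk is step 2. Hydrolysis may run on past the mono-ether stage, or base may degrade the quinone ring while the poorly soluble diether is still dissolving. The fallback for step 2 differentiates the two oxygens only after the chain is in place and sets out from compound 2. Reductive alkylation of an excess of commercial 2,5-dihydroxy-1,4-benzoquinone with 2 and 6 (L-proline cat., CH2Cl2, 25 °C) should pass through 3-hexadecylidene-5-hydroxycyclohex-5-ene-1,2,4-trione F2, which is not isolated, to 3-hexadecyl-2,5-dihydroxy-1,4-benzoquinone F3. A vinylogous Fischer esterification (MeOH, cat. H2SO4, reflux) at the less hindered C5 hydroxyl, whose carbon neighbours C6–H and not the chain, then returns to the route at compound 8.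

Third in risk is step 1. Over-oxidation to the acid level, ester formation through the hemiacetal, or oligomerisation of the aldehyde during concentration may occur. The fallback for step 1 avoids an oxidant that can act on the aldehyde and sets out from compound 1. Tosylation (TsCl, pyridine, CH2Cl2, 0 °C) should give hexadecyl 4-methylbenzenesulfonate F4, and Kornblum oxidation (DMSO, NaHCO3, 150 °C, short reaction time) returns to the route at compound 2.

**Further compounds**
F1 | step 3 | 3-hexadecyl-2,5-dimethoxy-1,4-benzoquinone | CCCCCCCCCCCCCCCCC1=C(OC)C(=O)C=C(OC)C1=O
F2 | step 2 | 3-hexadecylidene-5-hydroxycyclohex-5-ene-1,2,4-trione | CCCCCCCCCCCCCCCC=C1C(=O)C(=O)C=C(O)C1=O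
F3 | step 2 | 3-hexadecyl-2,5-dihydroxy-1,4-benzoquinone | CCCCCCCCCCCCCCCCC1=C(O)C(=O)C=C(O)C1=O
F4 | step 1 | hexadecyl 4-methylbenzenesulfonate | CCCCCCCCCCCCCCCCOS(=O)(=O)c1ccc(C)cc1
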